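The constants were chosen freely; the rest is arithmetic.

I began from late times: a target molecule that outlived the substrate could still leave by the over-reaction step, so what counted was how much target stood at the asked time.

    substrate + coupling partner → target + by-product (k1 = 8000 M⁻¹ s⁻¹)
    gas ⇌ coupling partner, rate k2*(csat - [coupling partner]) (k2 = 3.8 s⁻¹, csat = 0.28 mM)
    target → over-reaction product (k3 = 0.099 s⁻¹)
    substrate + target → side product (k4 = 530 M⁻¹ s⁻¹)

common to all: gas 0.28 mM (held); time 5.0 s

| run | substrate |
|---|---|
| larch | 0.0010 M |
| cedar | 0.0030 M |
| birch | 0.010 M |
| ash | 0.025 M |
| oak | 0.080 M |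

- percent here means substrate units held: one side product counts as two
- at the start none of coupling partner is dissolved
- "hardly changes" means that all values lie within two and a half points (for a concentration: within two and a half percent of the largest)
- run time (larch): 5.0 s

- [target] at the end for larch, cedar, birch, ash, oak, in this order
- the shape of the row from first to last (hardly changes / rises all the way / falls all the way / falls, then rises / rises, then falls)

The gas was held, but no coupling partner was dissolved at the start, so target had to wait for gas to cross. I therefore took the gas ceiling, the transfer coefficient times the saturation concentration, 0.00106 M s⁻¹, as the fastest possible supply of coupling partner. Over the run it allowed 0.00532 M, more than larch's charge of 0.0010 M but less than oak's 0.080 M. So I expected the charge to hold the row down at its low end and the gas to hold it down at its high end.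

Then I followed one target molecule in oak. At the fork, substrate at its charge removed it at 42.4 s⁻¹ and the over-reaction step at 0.099 s⁻¹, so I expected nearly all of oak's target to go to side product. I treated this loss in oak as pseudo-first-order in target, with substrate in excess. Setting supply equal to loss, I committed to the ceiling over that frequency, 2.51 × 10⁻⁵ M, for oak, and to a row that rises, then falls.

The forecast gave 5.600 × 10⁻⁴ M, 8.200 × 10⁻⁴ M, 7.300 × 10⁻⁴ M, 1.300 × 10⁻⁴ M and 2.900 × 10⁻⁵ M, a row that rises, then falls, holding that “leftover substrate eats the target”. For oak it stood higher than my figure.

The flasks gave 4.86 × 10⁻⁴ M, 8.16 × 10⁻⁴ M, 6.55 × 10⁻⁴ M, 1.28 × 10⁻⁴ M and 2.86 × 10⁻⁵ M, a row that rises, then falls.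

Oak ended with 87 % of its substrate, so its 2.51 × 10⁻⁵ M becomes 2.89 × 10⁻⁵ M when reckoned on what stood there, beside 2.86 × 10⁻⁵ M in the flask. Ash ended with 59 % of its charge, and the same ceiling over the loss frequency of the substrate standing in ash gives 1.36 × 10⁻⁴ M, beside 1.28 × 10⁻⁴ M in the flask.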